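## Retrosynthetic overview

- Numbering: C8 = acetoxy bridgehead, C7/C9 = its ArCH and OCH2 neighbours; C8' = CH bridgehead, C7'/C9' = its ArCH and OCH2 neighbours; ring A = C7'–O–C9–C8–C8', ring B = C7–O–C9'–C8'–C8.
- Feature: in ring A the oxygenated quaternary carbon C8 lies between the O–C9H2 unit and C8', a 3-hydroxy-2,3-dihydrofuran pattern that an α-bromo ketone and a β-keto ester give in one annulation.
- Endgame: the C8 acetate and free phenols come from the fully silylated 8-hydroxy lignan; the C7–aryl bond is cut to an arylzinc reagent and the ring B oxocarbenium ion (lactol acetate, from the ring B lactone).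
- The ring B lactone comes from a saturated ring A diester (C9' ester reduced, closure onto the C7 carboxyl); C7' and C8' come from hydrogenation and epimerisation of the dihydrofuran, both relayed from C8.
- Ring A is formed first (bonds C8–C8' and O–C9, stereocentre C8) from ethyl bromopyruvate and an aroylacetate by a cinchona-catalysed interrupted Feist–Bénary annulation; ring B is closed second.

Key step: step 3

Assumption: the pseudoenantiomeric catalysts (DHQD)2PYR and (DHQ)2PYR (hydroquinidine and hydroquinine 2,5-diphenyl-4,6-pyrimidinediyl diethers) give opposite carbinol configurations; the one that delivers the (S)-carbinol at C8 is used. Descriptors with primed locants refer to the lignan numbering above.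

## Route

Step 1
Reactants: 1 acetovanillone
Product: 2 1-[3-methoxy-4-(triisopropylsilyloxy)phenyl]ethanone
Conditions: TIPSCl, imidazole, DMF, 25 °C
Reagents that add atoms: triisopropylsilyl chloride, CC(C)[Si](Cl)(C(C)C)C(C)C
Why: Imidazole-promoted O-silylation masks the only acidic OH as a hindered aryl silyl ether that should tolerate the enolate, hydride and organometallic steps ahead and is removed by fluoride at the end.

Step 2
Reactants: 2 1-[3-methoxy-4-(triisopropylsilyloxy)phenyl]ethanone; 3 diethyl carbonate
Product: 4 ethyl 3-[3-methoxy-4-(triisopropylsilyloxy)phenyl]-3-oxopropanoate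
Conditions: NaH (2.5 equiv), THF, 65 °C; then AcOH, 0 °C
Reagents that add atoms: none
Why: Crossed Claisen condensation, in which the sodium enolate of the methyl ketone is acylated by the non-enolisable carbonate and the equilibrium is pulled over by deprotonation of the β-keto ester formed; no stereocentre arises.

Step 3
Reactants: 4 ethyl 3-[3-methoxy-4-(triisopropylsilyloxy)phenyl]-3-oxopropanoate; 5 ethyl bromopyruvate
Product: 7 diethyl (3S)-3-hydroxy-5-[3-methoxy-4-(triisopropylsilyloxy)phenyl]-2,3-dihydrofuran-3,4-dicarboxylate, via bromohydrin aldol adduct 6 (not isolated)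
Conditions: (DHQD)2PYR or (DHQ)2PYR (10 mol %, whichever gives the (S)-carbinol 7), proton sponge (1.1 equiv), THF, −78 °C; work-up without acid, Et3N-washed silica
Reagents that add atoms: none
Why: The quinuclidine nitrogen of the catalyst deprotonates β-keto ester 4 and holds the enolate as a chiral ammonium ion pair, whose carbon C8' adds to the very electrophilic ketone of 5 (aldol step, bond C8–C8') to give bromohydrin 6. The aroyl enol oxygen of 6 then displaces bromide at C9 (bond O–C9), closing ring A by a 5-exo-tet O-alkylation, while proton sponge, too hindered to be alkylated, takes up the HBr. The closest known reaction type is the cinchona-catalysed asymmetric interrupted Feist–Bénary reaction of ethyl bromopyruvate with 1,3-dicarbonyl compounds. The only new stereocentre, C8, is set in the aldol step by the catalyst, which selects the enantioface of the ketone; ring closure then turns C8' into an sp2 carbon and thereby locks C8 against retro-aldol cleavage. The step needs carbonyl addition before SN2 attack at CH2Br, O-cyclisation instead of epoxide closure by the tertiary alkoxide, and no dehydration to the furan; these are secured by the ketone lying between an ester and a CH2Br group, by the far higher acidity of the β-keto ester compared with the tertiary alcohol under a weak base, and by the exclusion of acid.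

Step 4
Reactants: 7 diethyl (3S)-3-hydroxy-5-[3-methoxy-4-(triisopropylsilyloxy)phenyl]-2,3-dihydrofuran-3,4-dicarboxylate
Product: 8 diethyl (3S)-3-(tert-butyldimethylsilyloxy)-5-[3-methoxy-4-(triisopropylsilyloxy)phenyl]-2,3-dihydrofuran-3,4-dicarboxylate
Conditions: TBSOTf (1.5 equiv), 2,6-lutidine (3 equiv), CH2Cl2, 0 → 25 °C
Reagents that add atoms: tert-butyldimethylsilyl triflate, CC(C)(C)[Si](C)(C)OS(=O)(=O)C(F)(F)F
Why: Silyl triflate silylation of the hindered tertiary alcohol under buffered, non-protic conditions installs a bulky group that shields one face of ring A and blocks loss of the C8 oxygen by aromatisation.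

Step 5
Reactants: 8 diethyl (3S)-3-(tert-butyldimethylsilyloxy)-5-[3-methoxy-4-(triisopropylsilyloxy)phenyl]-2,3-dihydrofuran-3,4-dicarboxylate
Product: 9 diethyl (2S,3S,4S)-4-(tert-butyldimethylsilyloxy)-2-[3-methoxy-4-(triisopropylsilyloxy)phenyl]oxolane-3,4-dicarboxylate (aryl, C3 ester and silyloxy group all cis)
Conditions: H2 (10 bar), 10% Pd/C, pyridine (0.5 equiv), EtOAc, 25 °C
Reagents that add atoms: none
Why: Heterogeneous catalytic hydrogenation should add both hydrogens syn to the tetrasubstituted enol ether double bond from the face opposite the silyloxy group on the allylic quaternary carbon C8, which sets C7' (aryl cis to the C8 oxygen, as in the target) and C8' (ester cis to aryl, corrected in step 6), while pyridine tempers the catalyst against C–O hydrogenolysis.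

Step 6
Reactants: 9 diethyl (2S,3S,4S)-4-(tert-butyldimethylsilyloxy)-2-[3-methoxy-4-(triisopropylsilyloxy)phenyl]oxolane-3,4-dicarboxylate
Product: 10 diethyl (2S,3R,4S)-4-(tert-butyldimethylsilyloxy)-2-[3-methoxy-4-(triisopropylsilyloxy)phenyl]oxolane-3,4-dicarboxylate (aryl and silyloxy on one face, both esters on the other)
Conditions: DBU (1 equiv), toluene, 80 °C
Reagents that add atoms: none
Why: Thermodynamic epimerisation through the C8' ester enolate should move the C9' ester away from the face crowded by the aryl and silyloxy groups to the face of the C7 ester; C8 has no α-hydrogen and C7'–H is not acidic, so only C8' changes.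

Step 7
Reactants: 10 diethyl (2S,3R,4S)-4-(tert-butyldimethylsilyloxy)-2-[3-methoxy-4-(triisopropylsilyloxy)phenyl]oxolane-3,4-dicarboxylate
Product: 12 (7'S,8S,8'R)-1-(tert-butyldimethylsilyloxy)-6-exo-[3-methoxy-4-(triisopropylsilyloxy)phenyl]-3,7-dioxabicyclo[3.3.0]octan-2-one (C1 = C8; C2 = C7; C5 = C8'; C6 = C7'), via hydroxy ester 11 (not isolated)
Conditions: LiBH4 (1.0 equiv), THF, 0 °C; aq NH4Cl; then PPTS (10 mol %), toluene, 50 °C
Reagents that add atoms: none
Why: Chemoselective borohydride reduction should take the ester on the tertiary carbon C8' in preference to the pivalate-like ester on the fully substituted, silyloxy-bearing C8, and acid-catalysed lactonisation of the cis hydroxy ester (5-exo-trig acyl substitution) then closes ring B as a cis-fused γ-lactone without touching a stereocentre.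

Step 8
Reactants: 12 the ring B lactone
Product: 13 (7'S,8S,8'R)-1-(tert-butyldimethylsilyloxy)-6-exo-[3-methoxy-4-(triisopropylsilyloxy)phenyl]-3,7-dioxabicyclo[3.3.0]octan-2-ol (lactol, C7 epimers)
Conditions: i-Bu2AlH (1.2 equiv), CH2Cl2, −78 °C; aq potassium sodium tartrate
Reagents that add atoms: none
Why: Partial reduction of a γ-lactone with diisobutylaluminium hydride stops at the tetrahedral aluminate at low temperature and gives the lactol on work-up; the anomeric mixture at C7 is of no consequence.

Step 9
Reactants: 13 the lactol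
Product: 14 (7'S,8S,8'R)-1-(tert-butyldimethylsilyloxy)-6-exo-[3-methoxy-4-(triisopropylsilyloxy)phenyl]-3,7-dioxabicyclo[3.3.0]oct-2-yl acetate (C7 epimers)
Conditions: Ac2O, pyridine, DMAP (10 mol %), CH2Cl2, 0 → 25 °C
Reagents that add atoms: acetic anhydride, CC(=O)OC(C)=O
Why: DMAP-catalysed acetylation of the hemiacetal hydroxyl gives the anomeric acetate, a storable precursor of the ring B oxocarbenium ion.

Step 10
Reactants: 15 4-bromo-2-methoxyphenol
Product: 16 (4-bromo-2-methoxyphenoxy)triisopropylsilane
Conditions: TIPSCl, imidazole, DMF, 25 °C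
Reagents that add atoms: triisopropylsilyl chloride, CC(C)[Si](Cl)(C(C)C)C(C)C
Why: Imidazole-promoted O-silylation protects the phenol so that the aryl bromide can be turned into an organometallic reagent.

Step 11
Reactants: 14 the lactol acetate; 16 (4-bromo-2-methoxyphenoxy)triisopropylsilane
Product: 19 (7R,8S,7'S,8'R)-8-(tert-butyldimethylsilyloxy)pinoresinol bis(triisopropylsilyl) ether, via aryllithium 17 (not isolated), via arylzinc bromide 18 (not isolated)
Conditions: 16 (2 equiv), n-BuLi, THF, −78 °C; ZnBr2, −78 → 0 °C; then 14, BF3·OEt2 (2 equiv), toluene/CH2Cl2, −78 → −20 °C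
Reagents that add atoms: none
Why: Bromine–lithium exchange and transmetalation give an arylzinc reagent that tolerates the Lewis acid, BF3·OEt2 ionises the anomeric acetate, and aryl transfer to C7 (Lewis acid-mediated substitution of an α-acetoxy ether by an organozinc reagent, a C-glycosylation-type arylation) should occur on the convex exo face, cis to the C8 silyloxy group as is usual for five-membered oxocarbenium ions with an alkoxy group on the adjacent carbon and away from the concave face closed by ring A, which sets C7.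

Step 12
Reactants: 19 the tris-silyl ether
Product: 20 (7R,8S,7'S,8'R)-8-hydroxypinoresinol
Conditions: TBAF (6 equiv), AcOH (6 equiv), THF, 25 → 50 °C
Reagents that add atoms: none
Why: Fluoride-mediated desilylation cleaves the two aryl silyl ethers quickly and the tertiary silyl ether on warming, and the acetic acid buffer keeps the phenols protonated so that the 4-hydroxybenzylic ether bonds at C7 and C7' are not opened through quinone methides.

Step 13
Reactants: 20 (7R,8S,7'S,8'R)-8-hydroxypinoresinol
Product: 21 (7R,8S,7'S,8'R)-8-acetoxypinoresinol 4,4'-di-O-acetate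
Conditions: Ac2O (6 equiv), Et3N, DMAP (1 equiv), CH2Cl2, 40 °C
Reagents that add atoms: acetic anhydride, CC(=O)OC(C)=O
Why: Exhaustive DMAP-mediated acyl transfer acetylates the two phenols at once and the hindered tertiary bridgehead alcohol more slowly, which places the required acetate on C8 without affecting a stereocentre.

Step 14
Reactants: 21 the triacetate
Product: 22 1-acetoxypinoresinol, (7R,8S,7'S,8'R)
Conditions: pyrrolidine (2.5 equiv), THF, 0 °C
Reagents that add atoms: none
Why: Chemoselective aminolysis, in which the aryl acetates react as activated esters with the secondary amine while the hindered tertiary alkyl acetate at C8 is inert, should release both phenols and give the target.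

## Compound list

1 | acetovanillone | CC(=O)c1ccc(O)c(OC)c1 | starting material
2 | 1-[3-methoxy-4-(triisopropylsilyloxy)phenyl]ethanone | CC(=O)c1ccc(O[Si](C(C)C)(C(C)C)C(C)C)c(OC)c1 | intermediate
3 | diethyl carbonate | CCOC(=O)OCC | starting material
4 | ethyl 3-[3-methoxy-4-(triisopropylsilyloxy)phenyl]-3-oxopropanoate | CCOC(=O)CC(=O)c1ccc(O[Si](C(C)C)(C(C)C)C(C)C)c(OC)c1 | intermediate
5 | ethyl bromopyruvate | CCOC(=O)C(=O)CBr | starting material
6 | diethyl (3R)-3-(bromomethyl)-3-hydroxy-2-[3-methoxy-4-(triisopropylsilyloxy)benzoyl]butanedioate (C2 epimers; C3 = C8, not isolated) | CCOC(=O)C(C(=O)c1ccc(O[Si](C(C)C)(C(C)C)C(C)C)c(OC)c1)[C@@](O)(C(=O)OCC)CBr | intermediate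
7 | diethyl (3S)-3-hydroxy-5-[3-methoxy-4-(triisopropylsilyloxy)phenyl]-2,3-dihydrofuran-3,4-dicarboxylate | COc1cc(C2=C(C(=O)OCC)[C@@](O)(C(=O)OCC)CO2)ccc1O[Si](C(C)C)(C(C)C)C(C)C | intermediate
8 | diethyl (3S)-3-(tert-butyldimethylsilyloxy)-5-[3-methoxy-4-(triisopropylsilyloxy)phenyl]-2,3-dihydrofuran-3,4-dicarboxylate | COc1cc(C2=C(C(=O)OCC)[C@@](O[Si](C)(C)C(C)(C)C)(C(=O)OCC)CO2)ccc1O[Si](C(C)C)(C(C)C)C(C)C | intermediate
9 | diethyl (2S,3S,4S)-4-(tert-butyldimethylsilyloxy)-2-[3-methoxy-4-(triisopropylsilyloxy)phenyl]oxolane-3,4-dicarboxylate | COc1cc([C@H]2OC[C@](O[Si](C)(C)C(C)(C)C)(C(=O)OCC)[C@H]2C(=O)OCC)ccc1O[Si](C(C)C)(C(C)C)C(C)C | intermediate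
10 | diethyl (2S,3R,4S)-4-(tert-butyldimethylsilyloxy)-2-[3-methoxy-4-(triisopropylsilyloxy)phenyl]oxolane-3,4-dicarboxylate | COc1cc([C@H]2OC[C@](O[Si](C)(C)C(C)(C)C)(C(=O)OCC)[C@@H]2C(=O)OCC)ccc1O[Si](C(C)C)(C(C)C)C(C)C | intermediate
11 | ethyl (3S,4R,5S)-3-(tert-butyldimethylsilyloxy)-4-(hydroxymethyl)-5-[3-methoxy-4-(triisopropylsilyloxy)phenyl]oxolane-3-carboxylate (not isolated) | COc1cc([C@H]2OC[C@](O[Si](C)(C)C(C)(C)C)(C(=O)OCC)[C@@H]2CO)ccc1O[Si](C(C)C)(C(C)C)C(C)C | intermediate
12 | (7'S,8S,8'R)-1-(tert-butyldimethylsilyloxy)-6-exo-[3-methoxy-4-(triisopropylsilyloxy)phenyl]-3,7-dioxabicyclo[3.3.0]octan-2-one | COc1cc([C@H]2OC[C@]3(O[Si](C)(C)C(C)(C)C)C(=O)OC[C@H]23)ccc1O[Si](C(C)C)(C(C)C)C(C)C | intermediate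
13 | the corresponding lactol, 3,7-dioxabicyclo[3.3.0]octan-2-ol (C7 epimers) | COc1cc([C@H]2OC[C@]3(O[Si](C)(C)C(C)(C)C)C(O)OC[C@H]23)ccc1O[Si](C(C)C)(C(C)C)C(C)C | intermediate
14 | the corresponding lactol acetate (C7 epimers) | COc1cc([C@H]2OC[C@]3(O[Si](C)(C)C(C)(C)C)C(OC(C)=O)OC[C@H]23)ccc1O[Si](C(C)C)(C(C)C)C(C)C | intermediate
15 | 4-bromo-2-methoxyphenol | COc1cc(Br)ccc1O | starting material
16 | (4-bromo-2-methoxyphenoxy)triisopropylsilane | COc1cc(Br)ccc1O[Si](C(C)C)(C(C)C)C(C)C | intermediate
17 | [3-methoxy-4-(triisopropylsilyloxy)phenyl]lithium (not isolated) | COc1cc([Li])ccc1O[Si](C(C)C)(C(C)C)C(C)C | intermediate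
18 | [3-methoxy-4-(triisopropylsilyloxy)phenyl]zinc bromide (not isolated) | COc1cc([Zn]Br)ccc1O[Si](C(C)C)(C(C)C)C(C)C | intermediate
19 | (7R,8S,7'S,8'R)-8-(tert-butyldimethylsilyloxy)pinoresinol bis(triisopropylsilyl) ether | COc1cc([C@H]2OC[C@]3(O[Si](C)(C)C(C)(C)C)[C@@H](c4ccc(O[Si](C(C)C)(C(C)C)C(C)C)c(OC)c4)OC[C@H]23)ccc1O[Si](C(C)C)(C(C)C)C(C)C | intermediate
20 | (7R,8S,7'S,8'R)-8-hydroxypinoresinol (1-hydroxypinoresinol) | COc1cc([C@H]2OC[C@]3(O)[C@@H](c4ccc(O)c(OC)c4)OC[C@H]23)ccc1O | intermediate
21 | (7R,8S,7'S,8'R)-8-acetoxypinoresinol 4,4'-di-O-acetate | COc1cc([C@H]2OC[C@]3(OC(C)=O)[C@@H](c4ccc(OC(C)=O)c(OC)c4)OC[C@H]23)ccc1OC(C)=O | intermediate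
22 | 1-acetoxypinoresinol, (7R,8S,7'S,8'R) | COc1cc([C@H]2OC[C@]3(OC(C)=O)[C@@H](c4ccc(O)c(OC)c4)OC[C@H]23)ccc1O | target

## Step count and risks

Total step count: 14. Longest linear sequence: 13 steps (steps 1–9 and 11–14; step 10 is a one-step side branch).

Three steps most likely to fail:

**Step 5.** The tetrasubstituted donor–acceptor alkene may resist hydrogenation, take up hydrogen from the silyl ether face (poor facial selectivity), or lose the allylic C8–O or the new benzylic C7'–O bond by hydrogenolysis. Fallback: setting out from 8, dissolving-metal conjugate reduction with Mg in MeOH (0 → 25 °C), the known reduction of β-aryl-β-alkoxy acrylates. The two hydrogens then arrive as protons, at C7' from the face away from the silyl ether and at C8' under equilibration by the Mg(OMe)2 formed. Ester exchange gives the 7',8'-trans dimethyl diester F1. Both alkoxy groups are lost in step 7, so F1 under the conditions of step 7 returns to the route at 12.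

**Step 11.** The aryl group may enter C7 from the concave face (poor or reversed facial selectivity because the C8 silyloxy group crowds the exo face), or the oxocarbenium ion may be consumed unproductively. Fallback: setting out from lactone 12, addition of aryllithium 17 (from 16, n-BuLi, THF, −78 °C) gives the C7 aryl hemiketal F2. Et3SiH with BF3·OEt2 (CH2Cl2, −78 °C) reduces it through the 7-aryl oxocarbenium ion. Hydride now takes the face that the aryl nucleophile preferred, so the aryl group ends up exo and the route is rejoined at 19, with steps 8 and 9 omitted.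

**Step 7.** Hydride may also attack the C7 ester (poor chemoselectivity, leading to the regioisomeric lactone), or the lactone may be reduced further once it forms. Fallback: setting out from 10, exhaustive reduction with LiAlH4 (THF, 0 °C) gives the diol F3. TESCl and imidazole (CH2Cl2, −20 °C) silylate the less hindered C9' hydroxyl, the C7 hydroxyl being neopentylic, to give the triethylsilyl ether F4. Dess–Martin oxidation gives the aldehyde F5. AcOH/THF/H2O removes the triethylsilyl group, and the freed C9' hydroxyl closes onto the aldehyde, which returns to the route at lactol 13, with step 8 omitted.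

Further compounds
F1 | step 5 | dimethyl (2S,3R,4S)-4-(tert-butyldimethylsilyloxy)-2-[3-methoxy-4-(triisopropylsilyloxy)phenyl]oxolane-3,4-dicarboxylate | COc1cc([C@H]2OC[C@](O[Si](C)(C)C(C)(C)C)(C(=O)OC)[C@@H]2C(=O)OC)ccc1O[Si](C(C)C)(C(C)C)C(C)C
F2 | step 11 | (7'S,8S,8'R)-1-(tert-butyldimethylsilyloxy)-2,6-bis[3-methoxy-4-(triisopropylsilyloxy)phenyl]-3,7-dioxabicyclo[3.3.0]octan-2-ol (C7 aryl hemiketal, C7 epimers) | COc1cc([C@H]2OC[C@]3(O[Si](C)(C)C(C)(C)C)C(O)(c4ccc(O[Si](C(C)C)(C(C)C)C(C)C)c(OC)c4)OC[C@H]23)ccc1O[Si](C(C)C)(C(C)C)C(C)C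
F3 | step 7 | [(2S,3R,4R)-4-(tert-butyldimethylsilyloxy)-4-(hydroxymethyl)-2-[3-methoxy-4-(triisopropylsilyloxy)phenyl]oxolan-3-yl]methanol | COc1cc([C@H]2OC[C@](O[Si](C)(C)C(C)(C)C)(CO)[C@@H]2CO)ccc1O[Si](C(C)C)(C(C)C)C(C)C
F4 | step 7 | [(3R,4R,5S)-3-(tert-butyldimethylsilyloxy)-5-[3-methoxy-4-(triisopropylsilyloxy)phenyl]-4-(triethylsilyloxymethyl)oxolan-3-yl]methanol | COc1cc([C@H]2OC[C@](O[Si](C)(C)C(C)(C)C)(CO)[C@@H]2CO[Si](CC)(CC)CC)ccc1O[Si](C(C)C)(C(C)C)C(C)C
F5 | step 7 | (3S,4R,5S)-3-(tert-butyldimethylsilyloxy)-5-[3-methoxy-4-(triisopropylsilyloxy)phenyl]-4-(triethylsilyloxymethyl)oxolane-3-carbaldehyde | COc1cc([C@H]2OC[C@](O[Si](C)(C)C(C)(C)C)(C=O)[C@@H]2CO[Si](CC)(CC)CC)ccc1O[Si](C(C)C)(C(C)C)C(C)C
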